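## Retrosynthetic overview

1. Target 16 ⇐ 13 by oxidative 4'-O-demethylation (ortho-quinone, then reduction) and 7-O-desilylation. The methyl ether bought in hesperetin keeps the two ring-B oxygens distinct until the last step.
2. 13 ⇐ aryl iodide 6 + tosylate 11: the C6–CH2 bond is made by nickel-catalysed electroreductive cross-electrophile coupling. The side-chain carbinol is bought in methyl (S)-glycerate acetonide 7.
3. 6 ⇐ 5 by [1,3] O→C geranyl shift to C2' (the only free ortho carbon, since C4' carries OMe); 5 ⇐ 3 + geraniol 4; 3 ⇐ hesperetin 1 by 7-O-silylation and 5-OH-directed C6 iodination.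
4. 11 ⇐ 7 by double MeMgBr addition, dehydration to the isopropenyl group, acetonide removal and primary tosylation.
5. No ring is built: rings A, C and B and the C2 stereocentre are bought together in (2S)-hesperetin.

Assumption: (2S)-hesperetin (aglycone of citrus hesperidin) is bought enantiopure and its ee is checked by chiral HPLC before use.

## Route

Step 1
Reactants: 1 (2S)-hesperetin
Product: 2 (2S)-7-[(tert-butyldimethylsilyl)oxy]-5-hydroxy-2-(3-hydroxy-4-methoxyphenyl)chroman-4-one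
Conditions: TBSCl (1.05 equiv), iPr2NEt (1.2 equiv), CH2Cl2–DMF, −20 °C to 0 °C
Reagents that add atoms: tert-butyldimethylsilyl chloride, CC(C)(C)[Si](C)(C)Cl
Why: Chemoselective O-silylation, because the amine deprotonates only the vinylogous-acid 7-OH (pKa about 7.5) while the 3'-OH (about 10) and the chelated 5-OH stay free, and the mild base leaves C2 untouched.

Step 2
Reactants: 2 (2S)-7-[(tert-butyldimethylsilyl)oxy]-5-hydroxy-2-(3-hydroxy-4-methoxyphenyl)chroman-4-one
Product: 3 (2S)-7-[(tert-butyldimethylsilyl)oxy]-5-hydroxy-2-(3-hydroxy-4-methoxyphenyl)-6-iodochroman-4-one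
Conditions: NIS (1.0 equiv), MeCN–CH2Cl2, 0 °C, dark
Reagents that add atoms: N-iodosuccinimide, O=C1CCC(=O)N1I
Why: Electrophilic aromatic iodination; 5,7-dioxygenated flavonoids with a free, hydrogen-bonded 5-OH are iodinated at C6, and the trioxygenated ring A is far more nucleophilic than the guaiacol ring B.

Step 3
Reactants: 3 (2S)-7-[(tert-butyldimethylsilyl)oxy]-5-hydroxy-2-(3-hydroxy-4-methoxyphenyl)-6-iodochroman-4-one, 4 geraniol
Product: 5 (2S)-7-[(tert-butyldimethylsilyl)oxy]-2-(3-{[(2E)-3,7-dimethylocta-2,6-dien-1-yl]oxy}-4-methoxyphenyl)-5-hydroxy-6-iodochroman-4-one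
Conditions: PPh3, DIAD, THF, 0 °C to rt
Reagents that add atoms: none
Why: Mitsunobu etherification of the only reactive phenol (3'-OH; the 5-OH is chelated) with the primary allylic alcohol goes by SN2 under neutral conditions that spare the labile 7-O-silyl ether, the E-alkene and C2.

Step 4
Reactants: 5 (2S)-7-[(tert-butyldimethylsilyl)oxy]-2-(3-{[(2E)-3,7-dimethylocta-2,6-dien-1-yl]oxy}-4-methoxyphenyl)-5-hydroxy-6-iodochroman-4-one
Product: 6 (2S)-7-[(tert-butyldimethylsilyl)oxy]-2-{2-[(2E)-3,7-dimethylocta-2,6-dien-1-yl]-3-hydroxy-4-methoxyphenyl}-5-hydroxy-6-iodochroman-4-one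
Conditions: montmorillonite K10 (dried), CH2Cl2, 0 °C, about 1 h
Reagents that add atoms: none
Why: Acid-clay-catalysed [1,3] O-to-C allyl shift through a tight geranyl cation/phenol ion pair; C4' carries OMe, so C2' is the only free ortho carbon, the linear E-geranyl unit is kept, and C8 is shielded by iodine and the silyl ether.

Step 5
Reactants: 7 methyl (4S)-2,2-dimethyl-1,3-dioxolane-4-carboxylate
Product: 8 2-[(4S)-2,2-dimethyl-1,3-dioxolan-4-yl]propan-2-ol
Conditions: MeMgBr (2.5 equiv), THF, 0 °C; then H2O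
Reagents that add atoms: methylmagnesium bromide, C[Mg]Br
Why: Double Grignard addition to the ester, a standard conversion of this glycerate that does not epimerise the α-alkoxy stereocentre.

Step 6
Reactants: 8 2-[(4S)-2,2-dimethyl-1,3-dioxolan-4-yl]propan-2-ol
Product: 9 (4R)-2,2-dimethyl-4-(prop-1-en-2-yl)-1,3-dioxolane
Conditions: Martin sulfurane, CH2Cl2, 0 °C to rt
Reagents that add atoms: none
Why: Martin sulfurane dehydration of the tertiary alcohol removes one of six methyl hydrogens in preference to the single hydrogen on the oxygen-bearing ring carbon, giving the isopropenyl group without touching the stereocentre (the descriptor changes only through priorities).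

Step 7
Reactants: 9 (4R)-2,2-dimethyl-4-(prop-1-en-2-yl)-1,3-dioxolane
Product: 10 (2R)-3-methylbut-3-ene-1,2-diol
Conditions: Dowex 50WX8 (H+ form), MeOH, rt
Reagents that add atoms: none
Why: Acid-catalysed transketalisation (acetonide methanolysis) frees the diol under conditions too mild to ionise the secondary allylic alcohol.

Step 8
Reactants: 10 (2R)-3-methylbut-3-ene-1,2-diol
Product: 11 (2R)-2-hydroxy-3-methylbut-3-en-1-yl 4-methylbenzenesulfonate
Conditions: TsCl (1.05 equiv), Bu2SnO (2 mol%), Et3N, CH2Cl2, 0 °C to rt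
Reagents that add atoms: 4-methylbenzenesulfonyl chloride, Cc1ccc(cc1)S(=O)(=O)Cl
Why: Stannylene-acetal-catalysed regioselective sulfonylation of the primary hydroxyl of a 1,2-diol, leaving the secondary allylic carbinol and its configuration untouched.

Step 9
Reactants: 6 (2S)-7-[(tert-butyldimethylsilyl)oxy]-2-{2-[(2E)-3,7-dimethylocta-2,6-dien-1-yl]-3-hydroxy-4-methoxyphenyl}-5-hydroxy-6-iodochroman-4-one, 11 (2R)-2-hydroxy-3-methylbut-3-en-1-yl 4-methylbenzenesulfonate
Product: 13 (2S)-7-[(tert-butyldimethylsilyl)oxy]-2-{2-[(2E)-3,7-dimethylocta-2,6-dien-1-yl]-3-hydroxy-4-methoxyphenyl}-5-hydroxy-6-[(2S)-2-hydroxy-3-methylbut-3-en-1-yl]chroman-4-one, via iodohydrin 12 (not isolated)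
Conditions: 11 (2 equiv), NaI (4 equiv), DMA, 40 °C, 2 h; then 6, NiBr2(dme) (10 mol%), 4,4'-dimethoxy-2,2'-bipyridine (12 mol%), undivided cell, Zn anode, Ni-foam cathode, 4 mA constant current, 2.5 F per mol of 6, rt, Ar
Reagents that add atoms: none
Why: Proposed new method: nickel-catalysed electroreductive cross-electrophile coupling has not been shown for a 2,6-dioxygenated ortho-hydroxyaryl iodide with an unprotected, enantiopure homoallylic iodohydrin made in situ from its tosylate; cathodically generated zerovalent nickel inserts into the C6–I bond (the iodide offsets the electron-rich ring and both flanking oxygen substituents are small), a monovalent nickel species abstracts iodine from 12 to give a primary radical that is captured by the aryl complex of divalent nickel, and reductive elimination from trivalent nickel forms the C6–CH2 bond, while the carbinol carbon is β to the radical and never becomes planar, so the configuration bought in 7 is kept (1,2-vinyl shift and β-hydroxide loss are slower than capture); the closest known reaction type is the electroreductive nickel/bipyridine aryl halide–alkyl halide cross-electrophile coupling together with the zinc-mediated nickel coupling of aryl halides with epoxide-derived iodohydrins.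

Step 10
Reactants: 13 (2S)-7-[(tert-butyldimethylsilyl)oxy]-2-{2-[(2E)-3,7-dimethylocta-2,6-dien-1-yl]-3-hydroxy-4-methoxyphenyl}-5-hydroxy-6-[(2S)-2-hydroxy-3-methylbut-3-en-1-yl]chroman-4-one
Product: 16 (2S)-2-{2-[(2E)-3,7-dimethylocta-2,6-dien-1-yl]-3,4-dihydroxyphenyl}-5,7-dihydroxy-6-[(2S)-2-hydroxy-3-methylbut-3-en-1-yl]chroman-4-one, via ortho-quinone 14 (not isolated), via silyl catechol 15 (not isolated)
Conditions: IBX (1.2 equiv), MeOH–THF, −25 °C to 0 °C; then aq. Na2S2O4, 0 °C; then KHF2, rt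
Reagents that add atoms: 2-iodoxybenzoic acid, O=C1OI(=O)(O)c2ccccc12
Why: IBX-mediated oxidative demethylation of the guaiacol unit (oxygen transfer to the methoxy-bearing ortho carbon, loss of methanol) gives ortho-quinone 14 at a temperature where the secondary alcohol, the alkenes and the silylated ring A are not attacked, dithionite reduces 14 to the catechol, and KHF2 cleaves the phenolic silyl ether, none of which touches C2 or the carbinol.

## Compound list

1 | (2S)-hesperetin, (2S)-5,7-dihydroxy-2-(3-hydroxy-4-methoxyphenyl)chroman-4-one | COc1ccc(cc1O)[C@@H]1CC(=O)c2c(O)cc(O)cc2O1 | starting material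
2 | (2S)-7-[(tert-butyldimethylsilyl)oxy]-5-hydroxy-2-(3-hydroxy-4-methoxyphenyl)chroman-4-one | COc1ccc(cc1O)[C@@H]1CC(=O)c2c(O)cc(O[Si](C)(C)C(C)(C)C)cc2O1 | intermediate
3 | (2S)-7-[(tert-butyldimethylsilyl)oxy]-5-hydroxy-2-(3-hydroxy-4-methoxyphenyl)-6-iodochroman-4-one | COc1ccc(cc1O)[C@@H]1CC(=O)c2c(O)c(I)c(O[Si](C)(C)C(C)(C)C)cc2O1 | intermediate
4 | geraniol, (2E)-3,7-dimethylocta-2,6-dien-1-ol | CC(C)=CCC/C(C)=C/CO | starting material
5 | (2S)-7-[(tert-butyldimethylsilyl)oxy]-2-(3-{[(2E)-3,7-dimethylocta-2,6-dien-1-yl]oxy}-4-methoxyphenyl)-5-hydroxy-6-iodochroman-4-one | COc1ccc(cc1OC/C=C(\C)CCC=C(C)C)[C@@H]1CC(=O)c2c(O)c(I)c(O[Si](C)(C)C(C)(C)C)cc2O1 | intermediate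
6 | (2S)-7-[(tert-butyldimethylsilyl)oxy]-2-{2-[(2E)-3,7-dimethylocta-2,6-dien-1-yl]-3-hydroxy-4-methoxyphenyl}-5-hydroxy-6-iodochroman-4-one | COc1ccc([C@@H]2CC(=O)c3c(O)c(I)c(O[Si](C)(C)C(C)(C)C)cc3O2)c(C/C=C(\C)CCC=C(C)C)c1O | intermediate
7 | methyl (4S)-2,2-dimethyl-1,3-dioxolane-4-carboxylate | COC(=O)[C@@H]1COC(C)(C)O1 | starting material
8 | 2-[(4S)-2,2-dimethyl-1,3-dioxolan-4-yl]propan-2-ol | CC(C)(O)[C@@H]1COC(C)(C)O1 | intermediate
9 | (4R)-2,2-dimethyl-4-(prop-1-en-2-yl)-1,3-dioxolane | C=C(C)[C@@H]1COC(C)(C)O1 | intermediate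
10 | (2R)-3-methylbut-3-ene-1,2-diol | C=C(C)[C@@H](O)CO | intermediate
11 | (2R)-2-hydroxy-3-methylbut-3-en-1-yl 4-methylbenzenesulfonate | C=C(C)[C@@H](O)COS(=O)(=O)c1ccc(C)cc1 | intermediate
12 | (2R)-1-iodo-3-methylbut-3-en-2-ol | C=C(C)[C@@H](O)CI | intermediate
13 | (2S)-7-[(tert-butyldimethylsilyl)oxy]-2-{2-[(2E)-3,7-dimethylocta-2,6-dien-1-yl]-3-hydroxy-4-methoxyphenyl}-5-hydroxy-6-[(2S)-2-hydroxy-3-methylbut-3-en-1-yl]chroman-4-one | C=C(C)[C@@H](O)Cc1c(O[Si](C)(C)C(C)(C)C)cc2c(c1O)C(=O)C[C@@H](c1ccc(OC)c(O)c1C/C=C(\C)CCC=C(C)C)O2 | intermediate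
14 | (2S)-7-[(tert-butyldimethylsilyl)oxy]-2-{2-[(2E)-3,7-dimethylocta-2,6-dien-1-yl]-3,4-dioxocyclohexa-1,5-dien-1-yl}-5-hydroxy-6-[(2S)-2-hydroxy-3-methylbut-3-en-1-yl]chroman-4-one | C=C(C)[C@@H](O)Cc1c(O[Si](C)(C)C(C)(C)C)cc2c(c1O)C(=O)C[C@@H](C1=C(C/C=C(\C)CCC=C(C)C)C(=O)C(=O)C=C1)O2 | intermediate
15 | (2S)-7-[(tert-butyldimethylsilyl)oxy]-2-{2-[(2E)-3,7-dimethylocta-2,6-dien-1-yl]-3,4-dihydroxyphenyl}-5-hydroxy-6-[(2S)-2-hydroxy-3-methylbut-3-en-1-yl]chroman-4-one | C=C(C)[C@@H](O)Cc1c(O[Si](C)(C)C(C)(C)C)cc2c(c1O)C(=O)C[C@@H](c1ccc(O)c(O)c1C/C=C(\C)CCC=C(C)C)O2 | intermediate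
16 | (2S)-2-{2-[(2E)-3,7-dimethylocta-2,6-dien-1-yl]-3,4-dihydroxyphenyl}-5,7-dihydroxy-6-[(2S)-2-hydroxy-3-methylbut-3-en-1-yl]chroman-4-one (CNP0120394.3) | C=C(C)[C@@H](O)Cc1c(O)cc2c(c1O)C(=O)C[C@@H](c1ccc(O)c(O)c1C/C=C(\C)CCC=C(C)C)O2 | target

## Step count and risks

Total step count: 10. Longest linear sequence: 6 steps (1 → 2 → 3 → 5 → 6 → 13 → 16; the branch 7 → 8 → 9 → 10 → 11 → 13 → 16 is equally long).

The three steps most likely to fail:

Step 4 (clay-promoted [1,3] shift). The geranyl cation may go to the para carbon C6' or to C8 of ring A, or the product may cyclise to a chroman on the clay. Fallback: give up the ether rearrangement and geranylate C2' directly. Compound 3 and geraniol 4 are heated on acidic Al2O3 in refluxing hexanes (alumina-directed ortho allylation of phenols with allylic alcohols). Phenol and alcohol are bound side by side on the surface, so only the ortho carbon reacts, and here that is C2'. This fallback sets out from 3 and comes back to the route at 6, leaving out 5; it makes no new compound.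

Step 9 (the proposed new coupling). Radical capture may be slow at the doubly ortho-substituted aryl nickel centre, the free phenols may cause protodeiodination, and 12 may close to the vinyl epoxide. The fallback uses known chemistry, sets out from 11 and 6 and comes back at 13. Compound 11 is silylated (Et3SiCl, imidazole, CH2Cl2) to (2R)-3-methyl-2-[(triethylsilyl)oxy]but-3-en-1-yl 4-methylbenzenesulfonate F1. NaI in acetone converts it into triethyl{[(2R)-1-iodo-3-methylbut-3-en-2-yl]oxy}silane F2. F2 is joined to 6 by the established zinc-powder-mediated nickel reductive coupling of aryl iodides with primary alkyl iodides (NiI2, 4,4'-di-tert-butyl-2,2'-bipyridine, pyridine, NaI, DMPU, 60 °C), giving (2S)-7-[(tert-butyldimethylsilyl)oxy]-2-{2-[(2E)-3,7-dimethylocta-2,6-dien-1-yl]-3-hydroxy-4-methoxyphenyl}-5-hydroxy-6-{(2S)-3-methyl-2-[(triethylsilyl)oxy]but-3-en-1-yl}chroman-4-one F3. PPTS in MeOH then frees the secondary alcohol and returns 13.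

Step 10 (oxidative demethylation). Ortho-quinone 14 may tautomerise and cyclise onto the neighbouring geranyl group, or IBX may attack the allylic alcohol. Fallback: unmask the catechol before the side chain is present, so that the last step is a fluoride deprotection and not an oxidation. It sets out from 6 and comes back at 16. The same IBX/Na2S2O4 sequence on 6 gives (2S)-7-[(tert-butyldimethylsilyl)oxy]-2-{2-[(2E)-3,7-dimethylocta-2,6-dien-1-yl]-3,4-dihydroxyphenyl}-5-hydroxy-6-iodochroman-4-one F4. TBSCl and imidazole in DMF give (2S)-2-{3,4-bis[(tert-butyldimethylsilyl)oxy]-2-[(2E)-3,7-dimethylocta-2,6-dien-1-yl]phenyl}-7-[(tert-butyldimethylsilyl)oxy]-5-hydroxy-6-iodochroman-4-one F5. Coupling with 11 under the conditions of step 9 gives (2S)-2-{3,4-bis[(tert-butyldimethylsilyl)oxy]-2-[(2E)-3,7-dimethylocta-2,6-dien-1-yl]phenyl}-7-[(tert-butyldimethylsilyl)oxy]-5-hydroxy-6-[(2S)-2-hydroxy-3-methylbut-3-en-1-yl]chroman-4-one F6. KHF2 in MeOH removes the three phenolic silyl groups and gives 16.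

Further compounds
F0 | step 4 | none | none
F1 | step 9 | (2R)-3-methyl-2-[(triethylsilyl)oxy]but-3-en-1-yl 4-methylbenzenesulfonate | C=C(C)[C@@H](O[Si](CC)(CC)CC)COS(=O)(=O)c1ccc(C)cc1
F2 | step 9 | triethyl{[(2R)-1-iodo-3-methylbut-3-en-2-yl]oxy}silane | C=C(C)[C@@H](O[Si](CC)(CC)CC)CI
F3 | step 9 | (2S)-7-[(tert-butyldimethylsilyl)oxy]-2-{2-[(2E)-3,7-dimethylocta-2,6-dien-1-yl]-3-hydroxy-4-methoxyphenyl}-5-hydroxy-6-{(2S)-3-methyl-2-[(triethylsilyl)oxy]but-3-en-1-yl}chroman-4-one | C=C(C)[C@@H](O[Si](CC)(CC)CC)Cc1c(O[Si](C)(C)C(C)(C)C)cc2c(c1O)C(=O)C[C@@H](c1ccc(OC)c(O)c1C/C=C(\C)CCC=C(C)C)O2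
F4 | step 10 | (2S)-7-[(tert-butyldimethylsilyl)oxy]-2-{2-[(2E)-3,7-dimethylocta-2,6-dien-1-yl]-3,4-dihydroxyphenyl}-5-hydroxy-6-iodochroman-4-one | Oc1ccc([C@@H]2CC(=O)c3c(O)c(I)c(O[Si](C)(C)C(C)(C)C)cc3O2)c(C/C=C(\C)CCC=C(C)C)c1O
F5 | step 10 | (2S)-2-{3,4-bis[(tert-butyldimethylsilyl)oxy]-2-[(2E)-3,7-dimethylocta-2,6-dien-1-yl]phenyl}-7-[(tert-butyldimethylsilyl)oxy]-5-hydroxy-6-iodochroman-4-one | CC(C)(C)[Si](C)(C)Oc1ccc([C@@H]2CC(=O)c3c(O)c(I)c(O[Si](C)(C)C(C)(C)C)cc3O2)c(C/C=C(\C)CCC=C(C)C)c1O[Si](C)(C)C(C)(C)C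
F6 | step 10 | (2S)-2-{3,4-bis[(tert-butyldimethylsilyl)oxy]-2-[(2E)-3,7-dimethylocta-2,6-dien-1-yl]phenyl}-7-[(tert-butyldimethylsilyl)oxy]-5-hydroxy-6-[(2S)-2-hydroxy-3-methylbut-3-en-1-yl]chroman-4-one | C=C(C)[C@@H](O)Cc1c(O[Si](C)(C)C(C)(C)C)cc2c(c1O)C(=O)C[C@@H](c1ccc(O[Si](C)(C)C(C)(C)C)c(O[Si](C)(C)C(C)(C)C)c1C/C=C(\C)CCC=C(C)C)O2
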